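**Retrosynthetic overview**

1. Locants: oxane O1, C2 (acrylate-bearing), C3, C4, C5 (chain-bearing), C6; chain C1'–C13' counted from the ring. The acrylic acid is carried as its primary allylic alcohol and oxidised last; the chain is cut at C1'–C2' into the α-sulfonyl carbanion of oxane 10 and terminal epoxide 17, with the C–S bond reduced afterwards.
2. Oxane 10 is cut at the C5–C6 ring bond: a 1,3-dioxane (7) is cleaved to a bromomethyl ether on O1, and the derived alkoxymethyl radical closes 6-exo onto a vinyl sulfone.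
3. Enabling feature: C6 is an unsubstituted OCH2 carbon bound only to O1 and C5, and O1 sits 1,3 to the oxygen of the future carboxyl carbon (C2–C(=CH2)–CH2O). C6 can therefore be stored as the acetal carbon of a six-membered methylene acetal over these two oxygens and released on O1 as a radical; C5 is the sixth atom (C6, O1, C2, C3, C4, C5) and its exocyclic CH2 (C1') can carry the sulfone.
4. Stereocentres: C2 from a β-isocupreidine Morita–Baylis–Hillman reaction; C5 by 1,4-relay from C2 in the ring closure; C3'/C4' from Katsuki–Sharpless epoxidation of (2Z,6E)-farnesol and a Payne-type inversion at the secondary carbon.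
5. Ring order: temporary 1,3-dioxane (step 3), then the oxane (step 5), the only ring of the target.

Key step: step 5

Remark on the chemistry: (2Z,6E)-farnesol (11) is assumed to be bought isomerically pure; the target diol corresponds to syn addition to an E-alkene, so epoxidation plus one inversion needs the 2Z geometry.

**Route**

Step 1
Reactants: 1 pent-4-enal; 2 1,1,1,3,3,3-hexafluoropropan-2-yl prop-2-enoate
Product: 3 1,1,1,3,3,3-hexafluoropropan-2-yl (3R)-3-hydroxy-2-methylidenehept-6-enoate
Conditions: β-isocupreidine (10 mol%), DMF, −55 °C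
Reagents that add atoms: none
Why: Morita–Baylis–Hillman reaction in which the quinuclidine nitrogen of the catalyst adds to acrylate 2 and the enolate attacks aldehyde 1 from the face fixed by hydrogen bonding to the catalyst's phenolic OH, which with this catalyst/acrylate pair should give the 3R adduct (the future C2).

Step 2
Reactants: 3 1,1,1,3,3,3-hexafluoropropan-2-yl (3R)-3-hydroxy-2-methylidenehept-6-enoate
Product: 4 (3R)-2-methylidenehept-6-ene-1,3-diol
Conditions: iBu2AlH (3.5 equiv), CH2Cl2, −78 → 0 °C; aq KNa tartrate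
Reagents that add atoms: none
Why: 1,2-reduction of the activated ester by iBu2AlH stores the acrylic acid carbon at the allylic alcohol level without touching the carbinol stereocentre.

Step 3
Reactants: 4 (3R)-2-methylidenehept-6-ene-1,3-diol
Product: 5 (4R)-4-(but-3-en-1-yl)-5-methylidene-1,3-dioxane
Conditions: CH2(OMe)2 (2 equiv), TsOH·H2O (cat.), 4 Å sieves, CH2Cl2, rt
Reagents that add atoms: dimethoxymethane, COCOC
Why: acid-catalysed transacetalisation closes the six-membered methylene acetal over the 1,3-diol, which protects both oxygens and installs the future C6 as the acetal carbon; no stereocentre is formed.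

Step 4
Reactants: 5 (4R)-4-(but-3-en-1-yl)-5-methylidene-1,3-dioxane; 6 phenyl vinyl sulfone
Product: 7 (4R)-5-methylidene-4-[(3E)-4-(phenylsulfonyl)but-3-en-1-yl]-1,3-dioxane
Conditions: second-generation Hoveyda–Grubbs catalyst RuCl2(H2IMes)(=CH-C6H4-2-OiPr) (5 mol%), CH2Cl2, 40 °C
Reagents that add atoms: none
Why: olefin cross-metathesis of the monosubstituted alkene with the electron-poor vinyl sulfone should give the E-alkenyl sulfone, while the 1,1-disubstituted exocyclic alkene is too hindered to enter the cycle.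

Step 5
Reactants: 7 (4R)-5-methylidene-4-[(3E)-4-(phenylsulfonyl)but-3-en-1-yl]-1,3-dioxane
Product: 10 2-[(2R,5S)-5-[(phenylsulfonyl)methyl]oxan-2-yl]prop-2-en-1-ol, via bromomethyl ether 8 (not isolated), via cyclised borinate 9 (not isolated)
Conditions: Me2BBr (1.1 equiv), CH2Cl2, −78 °C; volatiles off in vacuo; Bu3SnH, Et3B/air, PhMe, 0 °C; MeOH/aq NaHCO3 work-up
Reagents that add atoms: none
Why: Proposed new method: Me2BBr should bind the less hindered acetal oxygen (on the primary CH2), that C–O bond breaks and bromide caps the oxocarbenium ion on the secondary oxygen to give bromomethyl ether 8 with the primary oxygen parked as a borinate; Bu3Sn• then abstracts bromine, the nucleophilic alkoxymethyl radical at C6 adds to the β-carbon (C5) of the vinyl sulfone, the α-sulfonyl radical takes hydrogen from Bu3SnH, and methanolysis of the borinate frees the alcohol. The closest known reaction types are Me2BBr cleavage of methylene acetals of primary/secondary diols to bromomethyl ethers of the secondary oxygen, Bu3SnH cyclisations of alkoxymethyl radicals made from phenylselenomethyl ethers, and Giese additions of α-halo ether (glycosyl bromide) radicals; new is their telescoping, which trades an acetal C–O bond for the ring C–C bond. The oxane ring (O1, C2, C3, C4, C5, C6) closes in the 6-exo-trig mode. The new stereocentre C5 is controlled by C2 through a chair-like transition state with the branched C2 substituent and the sulfonylvinyl group both equatorial, which should give the 2,5-trans (5S) isomer. The step needs regioselective acetal cleavage, secured by the primary/secondary difference of the two oxygens (the regioisomeric bromomethyl ether cannot reach the acceptor and is only reduced), and 6-exo closure ahead of 1,5-hydrogen shift, direct reduction and 5-endo attack on the exocyclic alkene, secured by the polarity-matched vinyl sulfone.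

Step 6
Reactants: 11 (2Z,6E)-farnesol
Product: 12 [(2S,3R)-3-[(3E)-4,8-dimethylnona-3,7-dien-1-yl]-3-methyloxiran-2-yl]methanol
Conditions: Ti(OiPr)4 (10 mol%), L-(+)-diethyl tartrate (12 mol%), t-BuOOH, 4 Å sieves, CH2Cl2, −20 °C
Reagents that add atoms: tert-butyl hydroperoxide, CC(C)(C)OO
Why: Katsuki–Sharpless asymmetric epoxidation, in which the allylic alcohol directs the Ti(OiPr)4/tartrate complex to the 2,3-alkene only and the L-(+)-tartrate should deliver oxygen to the face that gives the (2S,3R)-cis-epoxide.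

Step 7
Reactants: 12 [(2S,3R)-3-[(3E)-4,8-dimethylnona-3,7-dien-1-yl]-3-methyloxiran-2-yl]methanol
Product: 14 (2R,3R,6E)-3,7,11-trimethyldodeca-6,10-diene-1,2,3-triol, via terminal epoxide alkoxide 13 (not isolated)
Conditions: NaOH (0.5 M aq), t-BuOH, 75 °C
Reagents that add atoms: water, O
Why: Payne rearrangement–opening, in which the C1 alkoxide displaces the epoxide oxygen at C2 with inversion to give 13 and hydroxide opens this terminal epoxide at the primary carbon, so C2 is inverted, C3 keeps its oxygen and the cis-epoxide maps onto the (2R,3R)-triol.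

Step 8
Reactants: 14 (2R,3R,6E)-3,7,11-trimethyldodeca-6,10-diene-1,2,3-triol
Product: 16 (2R,5E)-6,10-dimethyl-2-[(2R)-oxiran-2-yl]undeca-5,9-dien-2-ol, via primary tosylate 15 (not isolated)
Conditions: TsCl (1.05 equiv), Bu2SnO (2 mol%), Et3N, CH2Cl2, 0 °C; then DBU, 0 °C → rt
Reagents that add atoms: none
Why: Bu2SnO-catalysed sulfonylation selects the primary hydroxyl of the 1,2-diol and the secondary oxygen then closes the epoxide by 3-exo-tet displacement at the primary carbon (epoxide formation from a diol monosulfonate), so neither stereocentre is touched.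

Step 9
Reactants: 16 (2R,5E)-6,10-dimethyl-2-[(2R)-oxiran-2-yl]undeca-5,9-dien-2-ol
Product: 17 triethyl{[(2R,5E)-6,10-dimethyl-2-[(2R)-oxiran-2-yl]undeca-5,9-dien-2-yl]oxy}silane
Conditions: Et3SiOTf, 2,6-lutidine, CH2Cl2, −78 °C
Reagents that add atoms: triethylsilyl trifluoromethanesulfonate, CC[Si](CC)(CC)OS(=O)(=O)C(F)(F)F
Why: silylation of the tertiary alcohol removes the only acidic proton and blocks Payne-type return to the internal epoxide during the carbanion step.

Step 10
Reactants: 10 2-[(2R,5S)-5-[(phenylsulfonyl)methyl]oxan-2-yl]prop-2-en-1-ol; 17 triethyl{[(2R,5E)-6,10-dimethyl-2-[(2R)-oxiran-2-yl]undeca-5,9-dien-2-yl]oxy}silane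
Product: 19 2-[(2R,5S)-5-[(3R,4R,7E)-3-hydroxy-4,8,12-trimethyl-1-(phenylsulfonyl)-4-[(triethylsilyl)oxy]trideca-7,11-dien-1-yl]oxan-2-yl]prop-2-en-1-ol (both epimers at C1'), via dilithio sulfone 18 (not isolated)
Conditions: n-BuLi (2.05 equiv), THF, −78 °C; 17, BF3·OEt2, −78 °C; aq NH4Cl
Reagents that add atoms: none
Why: Julia-type alkylation of an α-sulfonyl carbanion with an epoxide, in which dianion 18 opens the BF3-activated terminal epoxide at its CH2 carbon to form the C1'–C2' bond with both carbinol centres untouched; the sulfone-bearing centre forms as a mixture and is erased in step 11.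

Step 11
Reactants: 19 the hydroxy sulfone from step 10
Product: 21 2-[(2R,5S)-5-[(3R,4R,7E)-3,4-dihydroxy-4,8,12-trimethyltrideca-7,11-dien-1-yl]oxan-2-yl]prop-2-en-1-ol, via desulfonylated silyl ether 20 (not isolated)
Conditions: Mg turnings, MeOH, 50 °C; then 1 M HCl, MeOH, 0 °C
Reagents that add atoms: none
Why: reductive desulfonylation by electron transfer from Mg in MeOH cleaves the alkyl C–S bond without reducing isolated alkenes, and the acidic stage removes the triethylsilyl ether; no stereocentre is affected.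

Step 12
Reactants: 21 the triol from step 11
Product: 22 2-[(2R,5S)-5-[(3R,4R,7E)-3,4-dihydroxy-4,8,12-trimethyltrideca-7,11-dien-1-yl]oxan-2-yl]prop-2-enal
Conditions: [Cu(MeCN)4]OTf (5 mol%), 2,2'-bipyridine, TEMPO, N-methylimidazole, MeCN, air, rt
Reagents that add atoms: none
Why: [Cu(MeCN)4]OTf/TEMPO aerobic alcohol oxidation (Stahl oxidation) is selective for the primary allylic alcohol over the secondary and tertiary hydroxyls and does not cleave the 1,2-diol.

Step 13
Reactants: 22 the enal from step 12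
Product: 23 2-[(2R,5S)-5-[(3R,4R,7E)-3,4-dihydroxy-4,8,12-trimethyltrideca-7,11-dien-1-yl]oxan-2-yl]prop-2-enoic acid
Conditions: NaClO2, NaH2PO4, 2-methylbut-2-ene, t-BuOH/H2O, 0 °C → rt
Reagents that add atoms: sodium chlorite, [Na+].[O-]Cl=O
Why: Pinnick oxidation converts the enal to the acrylic acid, with 2-methylbut-2-ene scavenging hypochlorite so that the trisubstituted alkenes are not chlorinated.

**Compound list**

1 | pent-4-enal | C=CCCC=O | starting material
2 | 1,1,1,3,3,3-hexafluoropropan-2-yl prop-2-enoate | C=CC(=O)OC(C(F)(F)F)C(F)(F)F | starting material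
3 | 1,1,1,3,3,3-hexafluoropropan-2-yl (3R)-3-hydroxy-2-methylidenehept-6-enoate | C=C(C(=O)OC(C(F)(F)F)C(F)(F)F)[C@H](O)CCC=C | intermediate
4 | (3R)-2-methylidenehept-6-ene-1,3-diol | C=C(CO)[C@H](O)CCC=C | intermediate
5 | (4R)-4-(but-3-en-1-yl)-5-methylidene-1,3-dioxane | C=C1COCO[C@@H]1CCC=C | intermediate
6 | phenyl vinyl sulfone | C=CS(=O)(=O)c1ccccc1 | starting material
7 | (4R)-5-methylidene-4-[(3E)-4-(phenylsulfonyl)but-3-en-1-yl]-1,3-dioxane | C=C1COCO[C@@H]1CC/C=C/S(=O)(=O)c1ccccc1 | intermediate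
8 | (3R,6E)-3-(bromomethoxy)-2-methylidene-7-(phenylsulfonyl)hept-6-en-1-yl dimethylborinate | C=C(COB(C)C)[C@H](OCBr)CC/C=C/S(=O)(=O)c1ccccc1 | intermediate (not isolated)
9 | 2-[(2R,5S)-5-[(phenylsulfonyl)methyl]oxan-2-yl]prop-2-en-1-yl dimethylborinate | C=C(COB(C)C)[C@H]1CC[C@H](CS(=O)(=O)c2ccccc2)CO1 | intermediate (not isolated)
10 | 2-[(2R,5S)-5-[(phenylsulfonyl)methyl]oxan-2-yl]prop-2-en-1-ol (2,5-trans) | C=C(CO)[C@H]1CC[C@H](CS(=O)(=O)c2ccccc2)CO1 | intermediate
11 | (2Z,6E)-farnesol, (2Z,6E)-3,7,11-trimethyldodeca-2,6,10-trien-1-ol | OC/C=C(/C)CC/C=C(\C)CCC=C(C)C | starting material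
12 | [(2S,3R)-3-[(3E)-4,8-dimethylnona-3,7-dien-1-yl]-3-methyloxiran-2-yl]methanol | OC[C@@H]1O[C@]1(C)CC/C=C(\C)CCC=C(C)C | intermediate
13 | sodium (2R,5E)-6,10-dimethyl-2-[(2R)-oxiran-2-yl]undeca-5,9-dien-2-olate | C1O[C@H]1[C@](C)([O-])CC/C=C(\C)CCC=C(C)C.[Na+] | intermediate (not isolated)
14 | (2R,3R,6E)-3,7,11-trimethyldodeca-6,10-diene-1,2,3-triol | OC[C@@H](O)[C@](C)(O)CC/C=C(\C)CCC=C(C)C | intermediate
15 | (2R,3R,6E)-2,3-dihydroxy-3,7,11-trimethyldodeca-6,10-dien-1-yl 4-methylbenzenesulfonate | Cc1ccc(cc1)S(=O)(=O)OC[C@@H](O)[C@](C)(O)CC/C=C(\C)CCC=C(C)C | intermediate (not isolated)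
16 | (2R,5E)-6,10-dimethyl-2-[(2R)-oxiran-2-yl]undeca-5,9-dien-2-ol | C1O[C@H]1[C@](C)(O)CC/C=C(\C)CCC=C(C)C | intermediate
17 | triethyl{[(2R,5E)-6,10-dimethyl-2-[(2R)-oxiran-2-yl]undeca-5,9-dien-2-yl]oxy}silane | C1O[C@H]1[C@](C)(O[Si](CC)(CC)CC)CC/C=C(\C)CCC=C(C)C | intermediate
18 | O,C-dilithio derivative of 10 (lithium alkoxide and α-sulfonyl carbanion) | [Li]OCC(=C)[C@H]1CC[C@H](C([Li])S(=O)(=O)c2ccccc2)CO1 | intermediate (not isolated)
19 | 2-[(2R,5S)-5-[(3R,4R,7E)-3-hydroxy-4,8,12-trimethyl-1-(phenylsulfonyl)-4-[(triethylsilyl)oxy]trideca-7,11-dien-1-yl]oxan-2-yl]prop-2-en-1-ol, both epimers at C1' | C=C(CO)[C@H]1CC[C@H](C(S(=O)(=O)c2ccccc2)C[C@@H](O)[C@](C)(O[Si](CC)(CC)CC)CC/C=C(\C)CCC=C(C)C)CO1 | intermediate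
20 | 2-[(2R,5S)-5-[(3R,4R,7E)-3-hydroxy-4,8,12-trimethyl-4-[(triethylsilyl)oxy]trideca-7,11-dien-1-yl]oxan-2-yl]prop-2-en-1-ol | C=C(CO)[C@H]1CC[C@H](CC[C@@H](O)[C@](C)(O[Si](CC)(CC)CC)CC/C=C(\C)CCC=C(C)C)CO1 | intermediate (not isolated)
21 | 2-[(2R,5S)-5-[(3R,4R,7E)-3,4-dihydroxy-4,8,12-trimethyltrideca-7,11-dien-1-yl]oxan-2-yl]prop-2-en-1-ol | C=C(CO)[C@H]1CC[C@H](CC[C@@H](O)[C@](C)(O)CC/C=C(\C)CCC=C(C)C)CO1 | intermediate
22 | 2-[(2R,5S)-5-[(3R,4R,7E)-3,4-dihydroxy-4,8,12-trimethyltrideca-7,11-dien-1-yl]oxan-2-yl]prop-2-enal | C=C(C=O)[C@H]1CC[C@H](CC[C@@H](O)[C@](C)(O)CC/C=C(\C)CCC=C(C)C)CO1 | intermediate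
23 | 2-[(2R,5S)-5-[(3R,4R,7E)-3,4-dihydroxy-4,8,12-trimethyltrideca-7,11-dien-1-yl]oxan-2-yl]prop-2-enoic acid | C=C(C(=O)O)[C@H]1CC[C@H](CC[C@@H](O)[C@](C)(O)CC/C=C(\C)CCC=C(C)C)CO1 | target

**Step count and risks**

Total step count: 13. Longest linear sequence: 9 (steps 1–5, then 10–13); the epoxide arm is 4 steps (6–9).

Steps most likely to fail:

1. Step 5 (Proposed new method). What may go wrong: acetal cleavage with poor regiocontrol, or cationic capture of the oxocarbenium ion by the exocyclic alkene; hydrolysis of the bromomethyl ether during the solvent switch; reduction of the alkoxymethyl radical or 1,5-hydrogen shift from the allylic C4–H before ring closure; weak equatorial/axial discrimination at C5. Fallback with known chemistry, setting out from 4 and returning at 10: selective silylation of the primary hydroxyl (iPr3SiCl, imidazole) gives (3R)-2-methylidene-1-{[tri(propan-2-yl)silyl]oxy}hept-6-en-3-ol F1. Williamson etherification of the secondary alkoxide (NaH, bromoacetic acid, THF) gives the alkoxyacetic acid F2. Cross-metathesis with 6 (second-generation Hoveyda–Grubbs catalyst) gives the E-vinyl sulfone acid F3. Photoredox decarboxylation ([Ir(dF(CF3)ppy)2(dtbbpy)]PF6, K2HPO4, DMF, blue light) generates the same alkoxymethyl radical, and 6-exo Giese cyclisation gives the silyl ether of the oxane sulfone F4. Bu4NF then returns 10.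

2. Step 10. What may go wrong: slow attack of the hindered dianion on the epoxide, BF3-induced isomerisation of the epoxide to carbonyl compounds, or loss of the silyl group followed by Payne-type scrambling. Fallback that replaces epoxide opening by an alkylation, setting out from 14 (and 10) and returning at 21: the tosylation of step 8 is stopped at 15, which is isolated and converted (2,2-dimethoxypropane, pyridinium tosylate) into the acetonide tosylate F5. NaI in butanone gives the primary iodide F6. Alkylation of dilithio sulfone 18 (from 10 and n-BuLi) with F6 in THF/DMPU gives the acetonide sulfone F7. Mg in MeOH gives the desulfonylated acetonide F8, and aqueous acetic acid returns 21.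

3. Step 1. What may go wrong: low conversion and erosion of enantioselectivity with an unbranched, enolisable aldehyde, together with acrylate oligomerisation. Fallback that sets C2 by reagent-controlled ketone reduction, setting out from 1 and returning at 4: addition of the alkenyllithium made from tert-butyl[(2-bromoprop-2-en-1-yl)oxy]dimethylsilane and t-BuLi gives the racemic silyl-protected allylic alcohol F9. Dess–Martin periodinane gives the enone F10. Corey–Bakshi–Shibata reduction ((S)-2-methyl-CBS-oxazaborolidine, catecholborane, −78 °C; the 2-substituted alkenyl group acting as the large group) should give the (3R)-alcohol F11. Bu4NF then returns 4.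

**Further compounds**

F1 | step 5 | (3R)-2-methylidene-1-{[tri(propan-2-yl)silyl]oxy}hept-6-en-3-ol | C=C(CO[Si](C(C)C)(C(C)C)C(C)C)[C@H](O)CCC=C
F2 | step 5 | {[(3R)-2-methylidene-1-{[tri(propan-2-yl)silyl]oxy}hept-6-en-3-yl]oxy}acetic acid | C=C(CO[Si](C(C)C)(C(C)C)C(C)C)[C@H](OCC(=O)O)CCC=C
F3 | step 5 | {[(3R,6E)-2-methylidene-7-(phenylsulfonyl)-1-{[tri(propan-2-yl)silyl]oxy}hept-6-en-3-yl]oxy}acetic acid | C=C(CO[Si](C(C)C)(C(C)C)C(C)C)[C@H](OCC(=O)O)CC/C=C/S(=O)(=O)c1ccccc1
F4 | step 5 | tri(propan-2-yl)silyl ether of 10, {2-[(2R,5S)-5-[(phenylsulfonyl)methyl]oxan-2-yl]prop-2-en-1-yl}oxy-tri(propan-2-yl)silane | C=C(CO[Si](C(C)C)(C(C)C)C(C)C)[C@H]1CC[C@H](CS(=O)(=O)c2ccccc2)CO1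
F5 | step 10 | [(4R,5R)-5-[(3E)-4,8-dimethylnona-3,7-dien-1-yl]-2,2,5-trimethyl-1,3-dioxolan-4-yl]methyl 4-methylbenzenesulfonate | Cc1ccc(cc1)S(=O)(=O)OC[C@H]1OC(C)(C)O[C@]1(C)CC/C=C(\C)CCC=C(C)C
F6 | step 10 | (4S,5R)-5-[(3E)-4,8-dimethylnona-3,7-dien-1-yl]-4-(iodomethyl)-2,2,5-trimethyl-1,3-dioxolane | IC[C@H]1OC(C)(C)O[C@]1(C)CC/C=C(\C)CCC=C(C)C
F7 | step 10 | 2-[(2R,5S)-5-{2-[(4R,5R)-5-[(3E)-4,8-dimethylnona-3,7-dien-1-yl]-2,2,5-trimethyl-1,3-dioxolan-4-yl]-1-(phenylsulfonyl)ethyl}oxan-2-yl]prop-2-en-1-ol, both epimers at the sulfone carbon | C=C(CO)[C@H]1CC[C@H](C(S(=O)(=O)c2ccccc2)C[C@H]2OC(C)(C)O[C@]2(C)CC/C=C(\C)CCC=C(C)C)CO1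
F8 | step 10 | 2-[(2R,5R)-5-{2-[(4R,5R)-5-[(3E)-4,8-dimethylnona-3,7-dien-1-yl]-2,2,5-trimethyl-1,3-dioxolan-4-yl]ethyl}oxan-2-yl]prop-2-en-1-ol | C=C(CO)[C@H]1CC[C@H](CC[C@H]2OC(C)(C)O[C@]2(C)CC/C=C(\C)CCC=C(C)C)CO1
F9 | step 1 | racemic 1-{[tert-butyl(dimethyl)silyl]oxy}-2-methylidenehept-6-en-3-ol | C=C(CO[Si](C)(C)C(C)(C)C)C(O)CCC=C
F10 | step 1 | 1-{[tert-butyl(dimethyl)silyl]oxy}-2-methylidenehept-6-en-3-one | C=C(CO[Si](C)(C)C(C)(C)C)C(=O)CCC=C
F11 | step 1 | (3R)-1-{[tert-butyl(dimethyl)silyl]oxy}-2-methylidenehept-6-en-3-ol | C=C(CO[Si](C)(C)C(C)(C)C)[C@H](O)CCC=C
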